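The route rests on cutting the aryl ketone bond C4–C4a of the chromanone. Ring A (C4a–C5–C6–C7–C8–C8a) is a 2-methylphloroglucinol unit: in an open (R)-2-aryl-3-aryloxypropanoic acid its two carbons ortho to the ether oxygen (future C4a and C8) are equivalent by symmetry and each is activated by three oxygen donors. An intramolecular Friedel–Crafts acylation therefore closes the pyranone ring in one operation, without any regiochemical question and under conditions mild enough to keep the C3 stereocentre, which is set earlier by an auxiliary-controlled aldol hydroxymethylation. The precursor carries the geranylated ring B and all four phenols as methoxymethyl ethers.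

Key step: step 11

Assumption: the single stereocentre of the target is read as (3R); compounds 1, 5, 7 and 13 are taken as commercial. Abbreviations: geranyl = (2E)-3,7-dimethylocta-2,6-dien-1-yl; MOM = methoxymethyl; HFIP = 1,1,1,3,3,3-hexafluoropropan-2-ol.

Step 1
Reactants: 1 2-methylresorcinol
Product: 2 1,3-bis(methoxymethoxy)-2-methylbenzene
Conditions: MOMCl (2.5 equiv), i-Pr2NEt, CH2Cl2, 0 °C → rt
Reagents that add atoms: chloromethyl methyl ether, COCCl
Why: Base-mediated O-alkylation (Williamson-type acetal formation) of both phenols with the reactive α-chloro ether should give the bis-MOM ether, which is stable to the borylation and to all later basic steps.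

Step 2
Reactants: 2 1,3-bis(methoxymethoxy)-2-methylbenzene
Product: 4 3,5-bis(methoxymethoxy)-4-methylphenol, via aryl pinacol boronate 3 (not isolated)
Conditions: [Ir(OMe)(cod)]2 (1.5 mol%), 4,4′-di-tert-butyl-2,2′-bipyridine (3 mol%), B2pin2, THF, 80 °C; then 30% H2O2, aq NaOH, 0 °C → rt
Reagents that add atoms: hydrogen peroxide, OO
Why: Iridium-catalysed aromatic C–H borylation is governed by sterics and should take place only at the one C–H without an ortho substituent (para to the methyl group), and oxidation of the aryl boronate with basic peroxide then gives the phenol at that position.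

Step 3
Reactants: 5 4,6-dibromoresorcinol
Product: 6 1,5-dibromo-2,4-bis(methoxymethoxy)benzene
Conditions: MOMCl (2.5 equiv), i-Pr2NEt, CH2Cl2, 0 °C → rt
Reagents that add atoms: chloromethyl methyl ether, COCCl
Why: The same Williamson-type acetal formation masks both phenols as MOM ethers, which later stabilise the ortho-lithiated arenes by chelation.

Step 4
Reactants: 6 1,5-dibromo-2,4-bis(methoxymethoxy)benzene; 7 geranyl bromide
Product: 9 1-bromo-5-geranyl-2,4-bis(methoxymethoxy)benzene, via monolithiated arene 8 (not isolated)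
Conditions: n-BuLi (1.0 equiv), THF, −78 °C; CuBr·SMe2 (10 mol%), then 7, −78 → 0 °C
Reagents that add atoms: none
Why: Bromine–lithium exchange of one of the two equivalent bromides (the ortho acetal oxygen stabilises the aryllithium) followed by copper-catalysed SN2 allylation with the primary allylic bromide should install the geranyl chain with its E double bond intact.

Step 5
Reactants: 9 1-bromo-5-geranyl-2,4-bis(methoxymethoxy)benzene
Product: 11 2-[5-geranyl-2,4-bis(methoxymethoxy)phenyl]ethan-1-ol, via aryllithium 10 (not isolated)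
Conditions: n-BuLi (1.05 equiv), THF, −78 °C; ethylene oxide (3 equiv), −78 °C → rt; H2O
Reagents that add atoms: ethylene oxide, C1CO1
Why: A second bromine–lithium exchange, faster at −78 °C than deprotonation of the benzylic-allylic CH2, gives an aryllithium that opens the epoxide (nucleophilic ring opening) to the 2-arylethanol.

Step 6
Reactants: 11 2-[5-geranyl-2,4-bis(methoxymethoxy)phenyl]ethan-1-ol
Product: 12 [5-geranyl-2,4-bis(methoxymethoxy)phenyl]acetic acid
Conditions: TEMPO (20 mol%), PhI(OAc)2 (2.2 equiv), MeCN/H2O (1:1), rt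
Reagents that add atoms: water, O
Why: TEMPO-catalysed oxoammonium oxidation with PhI(OAc)2 as terminal oxidant takes the primary alcohol through the aldehyde hydrate to the acid and should leave the trisubstituted alkenes, the acetals and the electron-rich ring untouched.

Step 7
Reactants: 12 [5-geranyl-2,4-bis(methoxymethoxy)phenyl]acetic acid; 13 (4R)-4-benzyl-1,3-oxazolidin-2-one
Product: 15 (4R)-4-benzyl-3-{[5-geranyl-2,4-bis(methoxymethoxy)phenyl]acetyl}-1,3-oxazolidin-2-one, via mixed pivalic anhydride 14 (not isolated)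
Conditions: PivCl, Et3N, THF, −20 °C; then LiCl, 13, −20 °C → rt
Reagents that add atoms: none
Why: Mixed-anhydride N-acylation of the oxazolidinone (LiCl-assisted, attack at the less hindered arylacetyl carbonyl) attaches the chiral auxiliary without recourse to an acid chloride.

Step 8
Reactants: 15 (4R)-4-benzyl-3-{[5-geranyl-2,4-bis(methoxymethoxy)phenyl]acetyl}-1,3-oxazolidin-2-one
Product: 17 (4R)-4-benzyl-3-{(2R)-2-[5-geranyl-2,4-bis(methoxymethoxy)phenyl]-3-hydroxypropanoyl}-1,3-oxazolidin-2-one, via Z-boron enolate 16 (not isolated)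
Conditions: Bu2BOTf (1.1 equiv), i-Pr2NEt (1.2 equiv), CH2Cl2, −78 → 0 °C; CH2O gas (from paraformaldehyde, 150 °C, N2 stream), −78 → 0 °C; pH 7 buffer, MeOH, 30% H2O2, 0 °C
Reagents that add atoms: formaldehyde, C=O
Why: Evans aldol reaction: soft enolisation gives the Z-boron enolate, which adds to formaldehyde through a closed chair transition state with the auxiliary carbonyl turned away from the enolate oxygen, so that the benzyl group of the (R)-auxiliary blocks one face and the new stereocentre (the future C3) is set as R under auxiliary control; the boron reagent spares the aryl acetals that a titanium enolate procedure would endanger.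

Step 9
Reactants: 17 (4R)-4-benzyl-3-{(2R)-2-[5-geranyl-2,4-bis(methoxymethoxy)phenyl]-3-hydroxypropanoyl}-1,3-oxazolidin-2-one; 4 3,5-bis(methoxymethoxy)-4-methylphenol
Product: 18 (4R)-4-benzyl-3-{(2R)-3-[3,5-bis(methoxymethoxy)-4-methylphenoxy]-2-[5-geranyl-2,4-bis(methoxymethoxy)phenyl]propanoyl}-1,3-oxazolidin-2-one
Conditions: PPh3 (1.3 equiv), DIAD (1.3 equiv), toluene/THF, 0 °C → rt
Reagents that add atoms: none
Why: Mitsunobu reaction: the primary alcohol is activated as an alkoxyphosphonium ion and displaced at CH2 by the phenoxide of 4 (pKa about 10) in an SN2 reaction that does not touch the adjacent stereocentre.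

Step 10
Reactants: 18 (4R)-4-benzyl-3-{(2R)-3-[3,5-bis(methoxymethoxy)-4-methylphenoxy]-2-[5-geranyl-2,4-bis(methoxymethoxy)phenyl]propanoyl}-1,3-oxazolidin-2-one
Product: 20 (2R)-3-[3,5-bis(methoxymethoxy)-4-methylphenoxy]-2-[5-geranyl-2,4-bis(methoxymethoxy)phenyl]propanoic acid, via peroxy acid 19 (not isolated)
Conditions: LiOH (2 equiv), 30% H2O2 (4 equiv), THF/H2O (3:1), 0 °C; aq Na2SO3; 1 M HCl to pH 3, 0 °C
Reagents that add atoms: hydrogen peroxide, OO
Why: Hydroperoxide cleaves the imide selectively at the exocyclic carbonyl and is too weak a base to epimerise the α-aryl centre or to eliminate the β-aryloxy group, sulfite reduces the peracid to the acid, and the auxiliary 13 is released.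

Step 11
Reactants: 20 (2R)-3-[3,5-bis(methoxymethoxy)-4-methylphenoxy]-2-[5-geranyl-2,4-bis(methoxymethoxy)phenyl]propanoic acid
Product: 22 (3R)-3-[5-geranyl-2,4-bis(methoxymethoxy)phenyl]-5,7-bis(methoxymethoxy)-6-methylchroman-4-one, via acid chloride 21 (not isolated)
Conditions: 1-chloro-N,N,2-trimethylprop-1-en-1-amine (1.05 equiv), 2,6-di-tert-butyl-4-methylpyridine (1.5 equiv), CH2Cl2, 0 °C; then HFIP (0.02 M), 0 °C → rt
Reagents that add atoms: none
Why: The α-chloroenamine converts the acid under neutral conditions into acid chloride 21, whose carbonyl is activated by hydrogen bonding from HFIP to an acylium-like electrophile that attacks the ring A carbon ortho to the ether oxygen; loss of a proton from the arenium ion (taken up by the hindered pyridine) gives the aryl ketone, that is, the C4–C4a bond. The closest known reaction type is the HFIP-promoted intramolecular Friedel–Crafts acylation of 3-aryloxypropanoyl chlorides to chroman-4-ones. The pyranone ring (O1–C2–C3–C4–C4a–C8a) closes as a six-membered ring in a 6-exo-trig mode at the acyl carbon. No stereocentre is created, and the C3 centre from step 8 should be carried through because no base able to form a ketene or enol is present (the hindered pyridine only scavenges HCl). The step needs regio- and chemoselectivity: the two ortho carbons of the 3,5-bis(methoxymethoxy)-4-methylphenoxy ring are equivalent by symmetry and each is activated by three oxygen donors (ortho, ortho, para), so only one chromanone can form, whereas ring B could be reached only through a three- or four-membered ring, high dilution disfavours intermolecular acylation, and buffering keeps HCl from the acetals and the geranyl alkenes.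

Step 12
Reactants: 22 (3R)-3-[5-geranyl-2,4-bis(methoxymethoxy)phenyl]-5,7-bis(methoxymethoxy)-6-methylchroman-4-one
Product: 23 (3R)-3-[5-geranyl-2,4-dihydroxyphenyl]-5,7-dihydroxy-6-methylchroman-4-one
Conditions: HCl (cat., ca. 0.2 M in MeOH), MeOH/CH2Cl2 (4:1), 0 °C → rt
Reagents that add atoms: none
Why: Acid-catalysed acetal exchange with methanol (transacetalisation to dimethoxymethane) should free the four phenols, and the low acid concentration and temperature are chosen so that neither enolisation at C3 nor cyclisation of the geranyl chain onto the 4′-OH should compete.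

Compound list

1 | 2-methylresorcinol (2-methylbenzene-1,3-diol) | Cc1c(O)cccc1O | starting material
2 | 1,3-bis(methoxymethoxy)-2-methylbenzene | Cc1c(OCOC)cccc1OCOC | intermediate
3 | 2-[3,5-bis(methoxymethoxy)-4-methylphenyl]-4,4,5,5-tetramethyl-1,3,2-dioxaborolane | Cc1c(OCOC)cc(B2OC(C)(C)C(C)(C)O2)cc1OCOC | intermediate
4 | 3,5-bis(methoxymethoxy)-4-methylphenol | Cc1c(OCOC)cc(O)cc1OCOC | intermediate
5 | 4,6-dibromoresorcinol (4,6-dibromobenzene-1,3-diol) | Oc1cc(O)c(Br)cc1Br | starting material
6 | 1,5-dibromo-2,4-bis(methoxymethoxy)benzene | COCOc1cc(OCOC)c(Br)cc1Br | intermediate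
7 | geranyl bromide [(2E)-1-bromo-3,7-dimethylocta-2,6-diene] | CC(C)=CCC/C(C)=C/CBr | starting material
8 | [5-bromo-2,4-bis(methoxymethoxy)phenyl]lithium | [Li]c1cc(Br)c(OCOC)cc1OCOC | intermediate
9 | 1-bromo-5-[(2E)-3,7-dimethylocta-2,6-dien-1-yl]-2,4-bis(methoxymethoxy)benzene | CC(C)=CCC/C(C)=C/Cc1cc(Br)c(OCOC)cc1OCOC | intermediate
10 | {5-[(2E)-3,7-dimethylocta-2,6-dien-1-yl]-2,4-bis(methoxymethoxy)phenyl}lithium | CC(C)=CCC/C(C)=C/Cc1cc([Li])c(OCOC)cc1OCOC | intermediate
11 | 2-{5-[(2E)-3,7-dimethylocta-2,6-dien-1-yl]-2,4-bis(methoxymethoxy)phenyl}ethan-1-ol | CC(C)=CCC/C(C)=C/Cc1cc(CCO)c(OCOC)cc1OCOC | intermediate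
12 | {5-[(2E)-3,7-dimethylocta-2,6-dien-1-yl]-2,4-bis(methoxymethoxy)phenyl}acetic acid | CC(C)=CCC/C(C)=C/Cc1cc(CC(=O)O)c(OCOC)cc1OCOC | intermediate
13 | (4R)-4-benzyl-1,3-oxazolidin-2-one | O=C1N[C@H](Cc2ccccc2)CO1 | starting material
14 | mixed anhydride of acid 12 and pivalic acid | CC(C)=CCC/C(C)=C/Cc1cc(CC(=O)OC(=O)C(C)(C)C)c(OCOC)cc1OCOC | intermediate
15 | (4R)-4-benzyl-3-({5-[(2E)-3,7-dimethylocta-2,6-dien-1-yl]-2,4-bis(methoxymethoxy)phenyl}acetyl)-1,3-oxazolidin-2-one | CC(C)=CCC/C(C)=C/Cc1cc(CC(=O)N2[C@H](Cc3ccccc3)COC2=O)c(OCOC)cc1OCOC | intermediate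
16 | dibutylboron Z-enolate of imide 15 | CCCCB(CCCC)O/C(=C\c1cc(C/C=C(\C)CCC=C(C)C)c(OCOC)cc1OCOC)N1[C@H](Cc2ccccc2)COC1=O | intermediate
17 | (4R)-4-benzyl-3-[(2R)-2-{5-[(2E)-3,7-dimethylocta-2,6-dien-1-yl]-2,4-bis(methoxymethoxy)phenyl}-3-hydroxypropanoyl]-1,3-oxazolidin-2-one | CC(C)=CCC/C(C)=C/Cc1cc([C@H](CO)C(=O)N2[C@H](Cc3ccccc3)COC2=O)c(OCOC)cc1OCOC | intermediate
18 | (4R)-4-benzyl-3-[(2R)-3-[3,5-bis(methoxymethoxy)-4-methylphenoxy]-2-{5-[(2E)-3,7-dimethylocta-2,6-dien-1-yl]-2,4-bis(methoxymethoxy)phenyl}propanoyl]-1,3-oxazolidin-2-one | CC(C)=CCC/C(C)=C/Cc1cc([C@H](COc2cc(OCOC)c(C)c(OCOC)c2)C(=O)N2[C@H](Cc3ccccc3)COC2=O)c(OCOC)cc1OCOC | intermediate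
19 | (2R)-3-[3,5-bis(methoxymethoxy)-4-methylphenoxy]-2-{5-[(2E)-3,7-dimethylocta-2,6-dien-1-yl]-2,4-bis(methoxymethoxy)phenyl}propaneperoxoic acid | CC(C)=CCC/C(C)=C/Cc1cc([C@H](COc2cc(OCOC)c(C)c(OCOC)c2)C(=O)OO)c(OCOC)cc1OCOC | intermediate
20 | (2R)-3-[3,5-bis(methoxymethoxy)-4-methylphenoxy]-2-{5-[(2E)-3,7-dimethylocta-2,6-dien-1-yl]-2,4-bis(methoxymethoxy)phenyl}propanoic acid | CC(C)=CCC/C(C)=C/Cc1cc([C@H](COc2cc(OCOC)c(C)c(OCOC)c2)C(=O)O)c(OCOC)cc1OCOC | intermediate
21 | (2R)-3-[3,5-bis(methoxymethoxy)-4-methylphenoxy]-2-{5-[(2E)-3,7-dimethylocta-2,6-dien-1-yl]-2,4-bis(methoxymethoxy)phenyl}propanoyl chloride | CC(C)=CCC/C(C)=C/Cc1cc([C@H](COc2cc(OCOC)c(C)c(OCOC)c2)C(=O)Cl)c(OCOC)cc1OCOC | intermediate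
22 | (3R)-3-{5-[(2E)-3,7-dimethylocta-2,6-dien-1-yl]-2,4-bis(methoxymethoxy)phenyl}-5,7-bis(methoxymethoxy)-6-methyl-2,3-dihydro-4H-chromen-4-one | CC(C)=CCC/C(C)=C/Cc1cc([C@@H]2COc3cc(OCOC)c(C)c(OCOC)c3C2=O)c(OCOC)cc1OCOC | intermediate
23 | (3R)-3-{5-[(2E)-3,7-dimethylocta-2,6-dien-1-yl]-2,4-dihydroxyphenyl}-5,7-dihydroxy-6-methyl-2,3-dihydro-4H-chromen-4-one (CNP0348256.1) | CC(C)=CCC/C(C)=C/Cc1cc([C@@H]2COc3cc(O)c(C)c(O)c3C2=O)c(O)cc1O | target

Total step count: 12. Longest linear sequence: 10 steps (steps 3 to 12, from 4,6-dibromoresorcinol 5); steps 1 and 2 make the ring A phenol 4, which joins in step 9.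

Steps most likely to fail

Step 11. The acetal oxygen at C2′ sits ortho to the activated acyl group and may attack it (lactonisation with loss of the MOM group). The C3 configuration may also erode through ketene or enol formation, and insufficient buffering would let HCl strip acetals or add to the geranyl alkenes. The fallback separates ring closure from the stereocentre; it sets out from phenol 4 and bromide 9 and comes back at 22. Phenol 4 is O-alkylated with β-propiolactone (aq NaOH, 0 °C → rt, opening at CH2) to give 3-[3,5-bis(methoxymethoxy)-4-methylphenoxy]propanoic acid F1. The same chloroenamine/HFIP Friedel–Crafts cyclisation forms the same C4–C4a bond and should give 5,7-bis(methoxymethoxy)-6-methylchroman-4-one F2; this substrate has no stereocentre, no geranyl group and no acetal next to the acyl group. Palladium-catalysed α-arylation of the ketone with bromide 9 (Pd2(dba)3, XPhos, NaOt-Bu, toluene, 60 °C) should give racemic 3-[5-geranyl-2,4-bis(methoxymethoxy)phenyl]-5,7-bis(methoxymethoxy)-6-methylchroman-4-one F3. Noyori asymmetric transfer hydrogenation with dynamic kinetic resolution (RuCl(p-cymene)[(R,R)-TsDPEN], HCO2H/Et3N, 40 °C; the amine racemises C3 while one enantiomer is reduced) should give cis-(3R,4R)-3-[5-geranyl-2,4-bis(methoxymethoxy)phenyl]-5,7-bis(methoxymethoxy)-6-methylchroman-4-ol F4. Buffered Dess–Martin oxidation (DMP, NaHCO3, CH2Cl2, 0 °C) then returns to 22 without touching C3.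

Step 9. The activated primary alcohol lies β to the imide carbonyl and its α-aryl C–H is acidic, so β-elimination to the 2-arylacryloyl imide or epimerisation by the betaine/phenoxide base may compete with substitution. The fallback forms the same aryl–O bond from the aryl side without turning the alcohol into a leaving group; it sets out from boronate 3 and alcohol 17 and comes back at 18. Boronate 3 is isolated after the borylation instead of being oxidised and is converted with KHF2 (MeOH/H2O, rt) into potassium trifluoro[3,5-bis(methoxymethoxy)-4-methylphenyl]borate F5. Chan–Lam etherification of 17 with F5 (Cu(OAc)2·H2O 10 mol%, DMAP 20 mol%, 4 Å molecular sieves, O2, CH2Cl2, rt) should then give 18.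

Step 12. During the acid solvolysis the ketone may enolise at C3 (loss of enantiopurity), and the geranyl alkene may be protonated and cyclise onto the freed 4′-OH. The fallback avoids protic acid by exchanging the protecting group before unveiling; it sets out from 22 and comes back at 23. Treatment of 22 with TESOTf/2,2′-bipyridyl (CH2Cl2, 0 °C → rt) should exchange each aryl MOM ether for an aryl triethylsilyl ether and give (3R)-3-[5-geranyl-2,4-bis(triethylsilyloxy)phenyl]-6-methyl-5,7-bis(triethylsilyloxy)chroman-4-one F6. KHF2 in MeOH at rt should then cleave the phenolic silyl ethers at near-neutral pH to give 23.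

Further compounds

F1 | step 11 | 3-[3,5-bis(methoxymethoxy)-4-methylphenoxy]propanoic acid | Cc1c(OCOC)cc(OCCC(=O)O)cc1OCOC
F2 | step 11 | 5,7-bis(methoxymethoxy)-6-methyl-2,3-dihydro-4H-chromen-4-one | Cc1c(OCOC)cc2OCCC(=O)c2c1OCOC
F3 | step 11 | racemic 3-{5-[(2E)-3,7-dimethylocta-2,6-dien-1-yl]-2,4-bis(methoxymethoxy)phenyl}-5,7-bis(methoxymethoxy)-6-methyl-2,3-dihydro-4H-chromen-4-one | CC(C)=CCC/C(C)=C/Cc1cc(C2COc3cc(OCOC)c(C)c(OCOC)c3C2=O)c(OCOC)cc1OCOC
F4 | step 11 | (3R,4R)-3-{5-[(2E)-3,7-dimethylocta-2,6-dien-1-yl]-2,4-bis(methoxymethoxy)phenyl}-5,7-bis(methoxymethoxy)-6-methyl-3,4-dihydro-2H-chromen-4-ol | CC(C)=CCC/C(C)=C/Cc1cc([C@@H]2COc3cc(OCOC)c(C)c(OCOC)c3[C@@H]2O)c(OCOC)cc1OCOC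
F5 | step 9 | potassium trifluoro[3,5-bis(methoxymethoxy)-4-methylphenyl]borate | Cc1c(OCOC)cc([B-](F)(F)F)cc1OCOC.[K+]
F6 | step 12 | (3R)-3-{5-[(2E)-3,7-dimethylocta-2,6-dien-1-yl]-2,4-bis(triethylsilyloxy)phenyl}-6-methyl-5,7-bis(triethylsilyloxy)-2,3-dihydro-4H-chromen-4-one | CC(C)=CCC/C(C)=C/Cc1cc([C@@H]2COc3cc(O[Si](CC)(CC)CC)c(C)c(O[Si](CC)(CC)CC)c3C2=O)c(O[Si](CC)(CC)CC)cc1O[Si](CC)(CC)CC
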